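**Plan**

1. Retrosynthetic cuts, in order: the acid goes back to a TBDPS-protected primary alcohol. The central (E)-C=C of the side chain is cut by a Julia–Kocienski disconnection. The 1,2-dioxolane (numbered O1, O2, C3 bearing CH2CO2H, C4, C5 bearing the chain) is then cut across C4–C5 and O2–C3 at once.
2. Enabling feature: C5 is a methyl ketone carbon at the peroxyketal level, and C4H2–C3(CH3)(CH2R) is a 1,1-disubstituted alkene that can only give a tertiary cation at C3. A peroxycarbenium ion (C5=O1(+)–O2–Si) and this alkene therefore join in a [3+2] annulation. Both ring carbons are fully substituted, so the peroxide has no α-hydrogen and survives later base steps.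
3. Forward: (R)-citronellic acid, methyl ketone, ozonolysis to the keto ester, silyl enol ether, silyl monoperoxyketal. Annulation with silylated isoprenol builds the only non-aromatic ring. Then ester to aldehyde, olefination with a separately made styrenyl sulfone, desilylation, oxidation to the acid.
4. The side-chain alkenes are introduced only after the annulation, because they would compete as π-nucleophiles for the peroxycarbenium ion.
5. Stereochemistry: the chain (R)-methyl centre comes from (R)-citronellic acid. Both quaternary ring centres are set in the annulation under control of a confined chiral counteranion. The styrenyl E alkene comes from cross-metathesis and the central E alkene from the Julia–Kocienski step.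

Key step: step 6

Assumption: the sense of induction of the chiral anion cannot be derived from precedent; the (S,S) acid is written, and its enantiomer is taken instead if a first run shows that one to be matched with the required ring configuration.

**Route**

Step 1
Reactants: 1 (R)-citronellic acid [(3R)-3,7-dimethyloct-6-enoic acid]
Product: 2 (4R)-4,8-dimethylnon-7-en-2-one
Conditions: MeLi (2.2 equiv), Et2O, 0 °C to rt; then poured into cold 1 M HCl
Reagents that add atoms: methyllithium, [Li]C
Why: Addition of MeLi to the lithium carboxylate stops after one methyl group because the ketone is released only on the acidic quench (classical methyl ketone synthesis from a carboxylic acid and two equivalents of an organolithium), and the stereocentre, β to the carbonyl group, is not touched.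

Step 2
Reactants: 2 (4R)-4,8-dimethylnon-7-en-2-one
Product: 4 methyl (4R)-4-methyl-6-oxoheptanoate, via keto aldehyde 3 (not isolated)
Conditions: O3, 2.5 M NaOH in MeOH, CH2Cl2, −78 °C
Reagents that add atoms: ozone, [O-][O+]=O; methanol, CO
Why: Ozonolysis in methanolic NaOH cleaves the electron-rich trisubstituted alkene and oxidises the aldehyde 3 that forms at the chain end on to the methyl ester in the same flask, while the methyl ketone is inert to ozone and the low temperature holds back aldol reactions.

Step 3
Reactants: 4 methyl (4R)-4-methyl-6-oxoheptanoate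
Product: 5 methyl (4R)-4-methyl-6-[(triethylsilyl)oxy]hept-6-enoate (drawn as the 6-ene; the 5-ene regioisomers are carried along)
Conditions: Et3SiOTf (1.2 equiv), Et3N (1.5 equiv), CH2Cl2, 0 °C
Reagents that add atoms: triethylsilyl triflate, CC[Si](CC)(CC)OS(=O)(=O)C(F)(F)F
Why: Soft enolisation with a silyl triflate and an amine silylates the ketone and leaves the ester alone, and the regio- and geometric isomers need no separation because each of them carries the same oxygen-bearing carbon that becomes the ketal carbon in step 4.

Step 4
Reactants: 5 silyl enol ether (isomer mixture)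
Product: 6 methyl (4R)-4-methyl-6-[(triethylsilyl)oxy]-6-[(triethylsilyl)peroxy]heptanoate (both epimers at C6)
Conditions: Co(C11H19O2)2 [bis(2,2,6,6-tetramethylheptane-3,5-dionato)cobalt, divalent cobalt] (10 mol %), O2 (1 atm), Et3SiH (2 equiv), ClCH2CH2Cl, rt
Reagents that add atoms: dioxygen, O=O; triethylsilane, CC[SiH](CC)CC
Why: Mukaiyama–Isayama silylperoxidation (hydrogen-atom transfer from a cobalt hydride to the enol ether carbon β to oxygen, trapping of the α-siloxy radical by O2, silylation by Et3SiH) is the known way from silyl enol ethers to silyl monoperoxyketals; the new ketal centre forms as both epimers, which does not matter because it becomes planar again in step 6.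

Step 5
Reactants: 7 3-methylbut-3-en-1-ol
Product: 8 tert-butyl[(3-methylbut-3-en-1-yl)oxy]diphenylsilane
Conditions: tBuPh2SiCl, imidazole, CH2Cl2, rt
Reagents that add atoms: tert-butyldiphenylsilyl chloride, CC(C)(C)[Si](Cl)(c1ccccc1)c1ccccc1
Why: Standard silylation of a primary alcohol; the bulky, Lewis-acid-stable TBDPS ether is chosen so that the oxygen of the arm neither traps the cation of step 6 nor is lost there.

Step 6
Reactants: 6 silyl monoperoxyketal; 8 tert-butyl[(3-methylbut-3-en-1-yl)oxy]diphenylsilane
Product: 11 methyl (4R)-5-[(3R,5S)-5-{2-[(tert-butyldiphenylsilyl)oxy]ethyl}-3,5-dimethyl-1,2-dioxolan-3-yl]-4-methylpentanoate, via peroxycarbenium ion 9 (not isolated), via tertiary carbocation 10 (not isolated)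
Conditions: (S,S)-imidodiphosphorimidate acid HN[P(=NSO2CF3)(O2C20H10Ar2)]2 (Ar = 3,5-(CF3)2C6H3 at the 3,3'-positions of each 1,1'-binaphthalene-2,2'-diyl; 5 mol %), 8 (3 equiv), CH2Cl2, −78 °C
Reagents that add atoms: none
Why: Proposed new method: the chiral acid HX* is silylated in the flask, Et3Si–X* removes the siloxy group of 6 as (Et3Si)2O to leave peroxycarbenium ion 9 paired with the confined anion X*−, the CH2 terminus of alkene 8 adds to the cationic carbon to give tertiary carbocation 10, and the silylated peroxide oxygen of 10 captures that cation and hands Et3Si+ back to X*−, so that both ring bonds form in one silylium-catalysed chain. The closest known reaction types are the SnCl4-mediated [3+2] annulation of silyl monoperoxyketals with 1,1-disubstituted alkenes, which makes exactly these two bonds but without useful stereocontrol, and the enantioselective addition of alkenes and silyl nucleophiles to oxocarbenium ions paired with confined imidodiphosphorimidate anions (Prins-type 1,3-dioxane formation), so that only the union of the two is new. The 1,2-dioxolane closes by capture of a free tertiary cation in a five-membered transition state, formally 5-endo with respect to the former C=C but stepwise and therefore allowed. The ring carbon that carries the chain is set in the C–C bond formation, where the anion has to tell CH3 from the β-branched CH2 chain on the two faces of 9 (reagent control, the remote (R)-methyl centre adding only a small matched or mismatched bias), and the ring carbon that carries the silyloxyethyl arm is set in the ring closure, whose face should follow from the orientation of the alkene in the same chiral pocket as long as closure is faster than bond rotation in 10. The step needs ionisation at C–OSi and not at C–OO (the siloxy oxygen is the more basic site), one single π-nucleophile (the chain alkenes are therefore absent and only an ester and a silyl ether are present) and attack through the unsubstituted alkene terminus (secured by the 1,1-disubstitution, which makes 10 tertiary).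

Step 7
Reactants: 11 dioxolane methyl ester
Product: 12 (4R)-5-[(3R,5S)-5-{2-[(tert-butyldiphenylsilyl)oxy]ethyl}-3,5-dimethyl-1,2-dioxolan-3-yl]-4-methylpentanal
Conditions: iBu2AlH (1.1 equiv), CH2Cl2, −78 °C; MeOH, then aq. potassium sodium tartrate (KNaC4H4O6)
Reagents that add atoms: none
Why: Partial reduction of a methyl ester with one equivalent of iBu2AlH at −78 °C, where the aldehyde is released only on work-up; a dialkyl peroxide between two fully substituted carbons and the TBDPS ether should tolerate the hydride at this temperature.

Step 8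
Reactants: 13 styrene; 14 5-bromopent-1-ene
Product: 15 [(1E)-5-bromopent-1-en-1-yl]benzene
Conditions: 13 (3 equiv), second-generation Grubbs catalyst RuCl2(=CHPh)(PCy3)(H2IMes) (2 mol %), CH2Cl2, 40 °C
Reagents that add atoms: none
Why: Olefin cross-metathesis of a styrene with a terminal alkene, in which excess styrene suppresses homodimerisation of 14 and the conjugated product forms as the E isomer under thermodynamic control.

Step 9
Reactants: 15 [(1E)-5-bromopent-1-en-1-yl]benzene; 16 1-phenyl-1H-tetrazole-5-thiol
Product: 17 1-phenyl-5-{[(4E)-5-phenylpent-4-en-1-yl]sulfanyl}-1H-tetrazole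
Conditions: K2CO3, DMF, rt
Reagents that add atoms: none
Why: SN2 S-alkylation of the thiolate by a primary bromide.

Step 10
Reactants: 17 tetrazolyl sulfide
Product: 18 1-phenyl-5-{[(4E)-5-phenylpent-4-en-1-yl]sulfonyl}-1H-tetrazole
Conditions: (NH4)6Mo7O24·4H2O (10 mol %), 30% aq. H2O2, EtOH, 0 °C to rt
Reagents that add atoms: hydrogen peroxide, OO
Why: Molybdate-catalysed oxidation of the sulfide by H2O2 to the sulfone, under which an isolated styrenyl double bond is not epoxidised; the crystalline sulfone can be recrystallised to geometric purity.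

Step 11
Reactants: 12 dioxolane aldehyde; 18 tetrazolyl sulfone
Product: 19 tert-butyl{2-[(3S,5R)-3,5-dimethyl-5-[(2R,5E,9E)-2-methyl-10-phenyldeca-5,9-dien-1-yl]-1,2-dioxolan-3-yl]ethoxy}diphenylsilane
Conditions: 18, KN(SiMe3)2 (1.1 equiv), 1,2-dimethoxyethane, −60 °C; then 12, −60 °C to rt
Reagents that add atoms: none
Why: Julia–Kocienski olefination (addition of the metalated 1-phenyltetrazolyl sulfone to the aldehyde, Smiles rearrangement, loss of SO2 and tetrazolate), which with KN(SiMe3)2 in DME favours the E alkene from two unbranched partners; the peroxide has no α-hydrogen and the anion is consumed by the aldehyde at low temperature.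

Step 12
Reactants: 19 diene silyl ether
Product: 20 2-[(3S,5R)-3,5-dimethyl-5-[(2R,5E,9E)-2-methyl-10-phenyldeca-5,9-dien-1-yl]-1,2-dioxolan-3-yl]ethan-1-ol
Conditions: Bu4NF buffered with AcOH, THF, rt
Reagents that add atoms: none
Why: Fluoride cleavage of the silyl ether, buffered with AcOH so that the medium stays close to neutral; peroxide and alkenes are inert.

Step 13
Reactants: 20 primary alcohol
Product: 22 2-[(3R,5R)-3,5-dimethyl-5-[(2R,5E,9E)-2-methyl-10-phenyldeca-5,9-dien-1-yl]-1,2-dioxolan-3-yl]acetic acid, via aldehyde 21 (not isolated)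
Conditions: TEMPO (2,2,6,6-tetramethylpiperidin-1-oxyl, 20 mol %), PhI(OAc)2 (2.5 equiv), MeCN/H2O, rt
Reagents that add atoms: water, O
Why: Oxoammonium oxidation (TEMPO with PhI(OAc)2 in aqueous MeCN) takes the primary alcohol through aldehyde 21 to the carboxylic acid without touching the alkenes or the O–O bond and without base, so that the β-peroxy carbonyl compounds cannot undergo elimination; no stereocentre is affected (the ring descriptor at C3 changes from S to R only because the arm gains CIP priority).

**Compound list**

1 | (R)-citronellic acid, (3R)-3,7-dimethyloct-6-enoic acid | C[C@H](CCC=C(C)C)CC(=O)O | starting material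
2 | (4R)-4,8-dimethylnon-7-en-2-one | C[C@H](CCC=C(C)C)CC(C)=O | intermediate
3 | (4R)-4-methyl-6-oxoheptanal (keto aldehyde, not isolated) | C[C@H](CCC=O)CC(C)=O | intermediate
4 | methyl (4R)-4-methyl-6-oxoheptanoate | C[C@H](CCC(=O)OC)CC(C)=O | intermediate
5 | methyl (4R)-4-methyl-6-[(triethylsilyl)oxy]hept-6-enoate (with its 5-ene regioisomers) | C[C@H](CCC(=O)OC)CC(=C)O[Si](CC)(CC)CC | intermediate
6 | methyl (4R)-4-methyl-6-[(triethylsilyl)oxy]-6-[(triethylsilyl)peroxy]heptanoate (both C6 epimers) | C[C@H](CCC(=O)OC)CC(C)(O[Si](CC)(CC)CC)OO[Si](CC)(CC)CC | intermediate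
7 | 3-methylbut-3-en-1-ol | CC(=C)CCO | starting material
8 | tert-butyl[(3-methylbut-3-en-1-yl)oxy]diphenylsilane | CC(=C)CCO[Si](c1ccccc1)(c1ccccc1)C(C)(C)C | intermediate
9 | peroxycarbenium ion, [(4R)-7-methoxy-4-methyl-7-oxoheptan-2-ylidene][(triethylsilyl)oxy]oxonium (not isolated) | C[C@H](CCC(=O)OC)CC(C)=[O+]O[Si](CC)(CC)CC | intermediate
10 | tertiary carbocation from C–C bond formation between 9 and 8, charge on the carbon bearing CH3 and the silyloxyethyl arm, triethylsilylperoxy group on the neighbouring quaternary carbon (not isolated) | C[C@H](CCC(=O)OC)C[C@](C)(C[C+](C)CCO[Si](c1ccccc1)(c1ccccc1)C(C)(C)C)OO[Si](CC)(CC)CC | intermediate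
11 | methyl (4R)-5-[(3R,5S)-5-{2-[(tert-butyldiphenylsilyl)oxy]ethyl}-3,5-dimethyl-1,2-dioxolan-3-yl]-4-methylpentanoate | C[C@H](CCC(=O)OC)C[C@]1(C)C[C@](C)(CCO[Si](c2ccccc2)(c2ccccc2)C(C)(C)C)OO1 | intermediate
12 | (4R)-5-[(3R,5S)-5-{2-[(tert-butyldiphenylsilyl)oxy]ethyl}-3,5-dimethyl-1,2-dioxolan-3-yl]-4-methylpentanal | C[C@H](CCC=O)C[C@]1(C)C[C@](C)(CCO[Si](c2ccccc2)(c2ccccc2)C(C)(C)C)OO1 | intermediate
13 | styrene | C=Cc1ccccc1 | starting material
14 | 5-bromopent-1-ene | C=CCCCBr | starting material
15 | [(1E)-5-bromopent-1-en-1-yl]benzene | BrCCC/C=C/c1ccccc1 | intermediate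
16 | 1-phenyl-1H-tetrazole-5-thiol | Sc1nnnn1-c1ccccc1 | starting material
17 | 1-phenyl-5-{[(4E)-5-phenylpent-4-en-1-yl]sulfanyl}-1H-tetrazole | c1ccccc1/C=C/CCCSc1nnnn1-c1ccccc1 | intermediate
18 | 1-phenyl-5-{[(4E)-5-phenylpent-4-en-1-yl]sulfonyl}-1H-tetrazole | O=S(=O)(CCC/C=C/c1ccccc1)c1nnnn1-c1ccccc1 | intermediate
19 | tert-butyl{2-[(3S,5R)-3,5-dimethyl-5-[(2R,5E,9E)-2-methyl-10-phenyldeca-5,9-dien-1-yl]-1,2-dioxolan-3-yl]ethoxy}diphenylsilane | C[C@H](CC/C=C/CC/C=C/c1ccccc1)C[C@]1(C)C[C@](C)(CCO[Si](c2ccccc2)(c2ccccc2)C(C)(C)C)OO1 | intermediate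
20 | 2-[(3S,5R)-3,5-dimethyl-5-[(2R,5E,9E)-2-methyl-10-phenyldeca-5,9-dien-1-yl]-1,2-dioxolan-3-yl]ethan-1-ol | C[C@H](CC/C=C/CC/C=C/c1ccccc1)C[C@]1(C)C[C@](C)(CCO)OO1 | intermediate
21 | 2-[(3R,5R)-3,5-dimethyl-5-[(2R,5E,9E)-2-methyl-10-phenyldeca-5,9-dien-1-yl]-1,2-dioxolan-3-yl]acetaldehyde (not isolated) | C[C@H](CC/C=C/CC/C=C/c1ccccc1)C[C@]1(C)C[C@](C)(CC=O)OO1 | intermediate
22 | 2-[(3R,5R)-3,5-dimethyl-5-[(2R,5E,9E)-2-methyl-10-phenyldeca-5,9-dien-1-yl]-1,2-dioxolan-3-yl]acetic acid | C[C@H](CC/C=C/CC/C=C/c1ccccc1)C[C@]1(C)C[C@](C)(CC(=O)O)OO1 | target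

**Step count and risks**

Total step count: 13. Longest linear sequence: 9 steps (steps 1, 2, 3, 4, 6, 7, 11, 12, 13).

Steps most likely to fail:

1. Step 6 (proposed new method). The chiral ion pair may not discriminate the two faces at one or both new quaternary carbons. The strong acid may also trigger cationic oligomerisation of the alkene or Hock-type fragmentation of the peroxide before the C–C bond forms, so that the chain does not turn over. The fallback uses known chemistry and gives up reagent control. It sets out from 6 (with 8) and uses stoichiometric SnCl4 in CH2Cl2 at −78 °C, the established annulation of silyl monoperoxyketals with 1,1-disubstituted alkenes. This should give methyl (4R)-5-[5-{2-[(tert-butyldiphenylsilyl)oxy]ethyl}-3,5-dimethyl-1,2-dioxolan-3-yl]-4-methylpentanoate as the mixture of its ring diastereomers F1. Stereochemistry is then obtained by separation instead of induction. The (R)-methyl centre of the chain makes all ring isomers diastereomers, so preparative HPLC on silica should deliver the (3R,5S) isomer. The fallback comes back to the route at 11.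

2. Step 11. The E selectivity at the new non-conjugated double bond may erode, and such geometric isomers are hard to separate this far from any polar group. The amide base or the metalated sulfone may also attack the O–O bond. The fallback replaces kinetic E/Z control by a stereospecific elimination from a purified diastereomer (Horner–Wittig sequence). It sets out from ester 11 and bypasses 12. Bromide 15 is heated with ethyl diphenylphosphinite (Michaelis–Arbuzov) to give diphenyl[(4E)-5-phenylpent-4-en-1-yl]phosphane oxide F2. F2 is lithiated with n-BuLi in THF at −78 °C (two equivalents of the preformed anion) and C-acylated by 11 to give the β-keto phosphine oxide (1E,9R)-10-[(3R,5S)-5-{2-[(tert-butyldiphenylsilyl)oxy]ethyl}-3,5-dimethyl-1,2-dioxolan-3-yl]-5-(diphenylphosphoryl)-9-methyl-1-phenyldec-1-en-6-one F3. NaBH4 in EtOH should reduce F3 to the threo β-hydroxy phosphine oxide, the dec-1-en-6-ol F4, which is freed from any erythro isomer by chromatography or crystallisation. NaH in DMF then effects syn elimination of diphenylphosphinate, which can only give the E alkene. The fallback comes back to the route at 19.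

3. Step 7. The hydride may over-reduce the ester to the primary alcohol or attack the O–O bond if the temperature rises, and the aldehyde is sensitive on silica. The fallback separates reduction and oxidation. It sets out from 11, which is fully reduced with LiBH4 in THF at 0 °C to (4R)-5-[(3R,5S)-5-{2-[(tert-butyldiphenylsilyl)oxy]ethyl}-3,5-dimethyl-1,2-dioxolan-3-yl]-4-methylpentan-1-ol F5. F5 is oxidised with Dess–Martin periodinane in CH2Cl2 buffered with NaHCO3, and the fallback comes back to the route at 12.

**Further compounds**

F1 | step 6 | methyl (4R)-5-[5-{2-[(tert-butyldiphenylsilyl)oxy]ethyl}-3,5-dimethyl-1,2-dioxolan-3-yl]-4-methylpentanoate, mixture of the four ring diastereomers | C[C@H](CCC(=O)OC)CC1(C)CC(C)(CCO[Si](c2ccccc2)(c2ccccc2)C(C)(C)C)OO1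
F2 | step 11 | diphenyl[(4E)-5-phenylpent-4-en-1-yl]phosphane oxide | O=P(CCC/C=C/c1ccccc1)(c1ccccc1)c1ccccc1
F3 | step 11 | (1E,9R)-10-[(3R,5S)-5-{2-[(tert-butyldiphenylsilyl)oxy]ethyl}-3,5-dimethyl-1,2-dioxolan-3-yl]-5-(diphenylphosphoryl)-9-methyl-1-phenyldec-1-en-6-one (both C5 epimers) | C[C@H](CCC(=O)C(CC/C=C/c1ccccc1)P(=O)(c1ccccc1)c1ccccc1)C[C@]1(C)C[C@](C)(CCO[Si](c2ccccc2)(c2ccccc2)C(C)(C)C)OO1
F4 | step 11 | (1E,9R)-10-[(3R,5S)-5-{2-[(tert-butyldiphenylsilyl)oxy]ethyl}-3,5-dimethyl-1,2-dioxolan-3-yl]-5-(diphenylphosphoryl)-9-methyl-1-phenyldec-1-en-6-ol, threo at C5 and C6 (both threo isomers) | C[C@H](CCC(O)C(CC/C=C/c1ccccc1)P(=O)(c1ccccc1)c1ccccc1)C[C@]1(C)C[C@](C)(CCO[Si](c2ccccc2)(c2ccccc2)C(C)(C)C)OO1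
F5 | step 7 | (4R)-5-[(3R,5S)-5-{2-[(tert-butyldiphenylsilyl)oxy]ethyl}-3,5-dimethyl-1,2-dioxolan-3-yl]-4-methylpentan-1-ol | C[C@H](CCCO)C[C@]1(C)C[C@](C)(CCO[Si](c2ccccc2)(c2ccccc2)C(C)(C)C)OO1
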